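**Retrosynthetic overview**

1. The acid comes from methyl ester 25, whose 1,2-dioxane is closed last from mesylate-enoate 23 with H2O2 (SN2 with inversion at the mesylated carbinol, then 6-exo oxa-Michael), so the O–O bond never meets an organometallic reagent.
2. 23 comes from oxolane-2-carbaldehyde 18 by Cram-chelate Grignard addition (the exocyclic carbinol is relayed from the ring stereocentre), mesylation, acetal hydrolysis and Wittig olefination.
3. The oxolane contains the array O1–C2H–C3H2–C4H2–C5H: the C3–C4 bond joins two unsubstituted methylenes and C5 is a carbinol-type carbon. It is therefore cut across C3–C4 and O1–C5 into a three-atom O–C2–C3 unit (β-lithioalkoxide from chlorohydrin 12) and a two-atom C4–C5 unit (vicinal ditosylate 10). These are joined in one pot by C-alkylation and 5-exo-tet etherification with inversion, which gives the 2,5-trans ring directly.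
4. 10 comes from (S)-glycidyl tosylate and the trienyl Grignard reagent of bromide 6; the (Z,Z)-diene comes from Cadiot–Chodkiewicz coupling and Boland reduction.
5. Order of ring formation: oxolane (step 8), then 1,2-dioxane (step 15).

Key step: step 8

Remark: compounds 1, 3, 7, 11 and 19 (the last as its THF solution) are taken as purchasable.

**Step 1**
Reactants: 1 hex-1-en-5-yne
Product: 2 6-bromohex-1-en-5-yne
Conditions: NBS, AgNO3 (10 mol%), acetone, rt
Reagents that add atoms: N-bromosuccinimide, O=C1CCC(=O)N1Br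
Why: Silver-catalysed electrophilic bromination of the terminal alkyne C–H (through the silver acetylide) should give the 1-bromoalkyne and leave the isolated alkene untouched.

**Step 2**
Reactants: 2 6-bromohex-1-en-5-yne; 3 hept-6-yn-1-ol
Product: 4 tridec-12-ene-6,8-diyn-1-ol
Conditions: CuCl (5 mol%), NH2OH·HCl, n-BuNH2 (30% aq.), Et2O, 0 °C
Reagents that add atoms: none
Why: Cadiot–Chodkiewicz coupling (CuCl, the copper kept monovalent by hydroxylamine) joins the terminal alkyne of 3 to bromoalkyne 2 as the unsymmetrical 1,3-diyne, the free alcohol and the alkene being inert.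

**Step 3**
Reactants: 4 tridec-12-ene-6,8-diyn-1-ol
Product: 5 (6Z,8Z)-trideca-6,8,12-trien-1-ol
Conditions: Zn(Cu/Ag) couple, MeOH–H2O (1:1), 45 °C
Reagents that add atoms: none
Why: Boland reduction delivers hydrogen cis and only to conjugated triple bonds, so both alkynes of the diyne should become Z alkenes (this sets the Z,Z geometry) while the isolated terminal alkene is not reduced.

**Step 4**
Reactants: 5 (6Z,8Z)-trideca-6,8,12-trien-1-ol
Product: 6 (5Z,7Z)-13-bromotrideca-1,5,7-triene
Conditions: CBr4, PPh3, CH2Cl2, 0 °C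
Reagents that add atoms: tetrabromomethane, BrC(Br)(Br)Br
Why: The Appel reaction converts the primary alcohol into the bromide under neutral conditions that should not isomerise the Z,Z-diene.

**Step 5**
Reactants: 6 (5Z,7Z)-13-bromotrideca-1,5,7-triene; 7 (2S)-oxiran-2-ylmethyl 4-methylbenzenesulfonate [(S)-glycidyl tosylate]
Product: 9 (2S,9Z,11Z)-2-hydroxyhexadeca-9,11,15-trien-1-yl 4-methylbenzenesulfonate, via trienyl Grignard reagent 8 (not isolated)
Conditions: Mg, THF, rt; then 7, CuI (10 mol%), THF, −40 °C; aq. NH4Cl at −40 °C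
Reagents that add atoms: none
Why: Copper-catalysed epoxide opening: at low temperature the Grignard reagent attacks the unsubstituted epoxide carbon faster than it displaces the tosylate, and the untouched stereocentre is carried over as the (S)-carbinol.

**Step 6**
Reactants: 9 (2S,9Z,11Z)-2-hydroxyhexadeca-9,11,15-trien-1-yl 4-methylbenzenesulfonate
Product: 10 (2S,9Z,11Z)-hexadeca-9,11,15-triene-1,2-diyl bis(4-methylbenzenesulfonate)
Conditions: TsCl, Et3N, DMAP (cat.), CH2Cl2, 0 °C → rt
Reagents that add atoms: 4-methylbenzenesulfonyl chloride, Cc1ccc(cc1)S(Cl)(=O)=O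
Why: DMAP-catalysed tosylation of the secondary alcohol with retention gives the vicinal bis-electrophile, and the weak amine base should not close the epoxide at this temperature.

**Step 7**
Reactants: 11 (2R)-3-chloropropane-1,2-diol
Product: 12 (2R)-1-chloro-3-{[tri(propan-2-yl)silyl]oxy}propan-2-ol
Conditions: TIPSCl, imidazole, CH2Cl2, 0 °C
Reagents that add atoms: chlorotri(propan-2-yl)silane, CC(C)[Si](Cl)(C(C)C)C(C)C
Why: Selective silylation of the primary hydroxyl by the bulky silyl chloride; the TIPS ether is chosen because it should resist the arene radical anion and silyl shifts to oxygen or carbon in step 8.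

**Step 8**
Reactants: 10 (2S,9Z,11Z)-hexadeca-9,11,15-triene-1,2-diyl bis(4-methylbenzenesulfonate); 12 (2R)-1-chloro-3-{[tri(propan-2-yl)silyl]oxy}propan-2-ol
Product: 16 tri(propan-2-yl){[(2S,5R)-5-[(7Z,9Z)-tetradeca-7,9,13-trien-1-yl]oxolan-2-yl]methoxy}silane, via lithium chloroalkoxide 13 (not isolated), via C,O-dilithio reagent 14 (not isolated), via open-chain lithium alkoxide tosylate 15 (not isolated)
Conditions: 12 (2.5 equiv), n-BuLi, THF, −78 °C; LiDBB (lithium 4,4'-di-tert-butylbiphenylide, 2 equiv per 12), −78 °C; CuBr·SMe2 (10 mol%), then 10, −78 → −30 °C; DMPU, 0 → 40 °C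
Reagents that add atoms: none
Why: Proposed new method: deprotonation of 12 and reductive chlorine–lithium exchange give the β-lithioalkoxide 14, whose oxide oxygen is too poor a leaving group for fast β-elimination at −78 °C; under CuBr·SMe2 catalysis its carbanion displaces the primary tosylate of 10 (new C3–C4 bond of the ring), and on warming the lithium alkoxide of 15 displaces the secondary tosylate (new O1–C5 bond). The closest known reaction types are the copper-catalysed coupling of organolithium and Grignard reagents with primary tosylates, the alkylation of β-lithioalkoxides made from chlorohydrins or epoxides, and the double displacement of 1,2-cyclic sulfates or 1,2-bis-sulfonates by bis-nucleophiles. The oxolane closes in the 5-exo-tet mode (intramolecular Williamson etherification). C5 of the ring is set by inversion of the (S)-secondary tosylate to (R), and C2 is carried unchanged from 12, so the 2,5-trans ring should result without any diastereoselection being needed. The step needs carbon to react before oxygen and the primary sulfonate before the secondary one; this is secured by the much higher nucleophilicity of the organocopper species than of the lithium alkoxide at low temperature, by the steric difference between the two sulfonates, and by the absence of any acidifying group that could divert the closure to a cyclopropane.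

**Step 9**
Reactants: 16 tri(propan-2-yl){[(2S,5R)-5-[(7Z,9Z)-tetradeca-7,9,13-trien-1-yl]oxolan-2-yl]methoxy}silane
Product: 17 [(2S,5R)-5-[(7Z,9Z)-tetradeca-7,9,13-trien-1-yl]oxolan-2-yl]methanol
Conditions: TBAF, THF, 0 °C → rt
Reagents that add atoms: none
Why: Fluoride-mediated desilylation frees the primary alcohol without touching the triene or the ring.

**Step 10**
Reactants: 17 [(2S,5R)-5-[(7Z,9Z)-tetradeca-7,9,13-trien-1-yl]oxolan-2-yl]methanol
Product: 18 (2S,5R)-5-[(7Z,9Z)-tetradeca-7,9,13-trien-1-yl]oxolane-2-carbaldehyde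
Conditions: Dess–Martin periodinane, NaHCO3, CH2Cl2, 0 °C
Reagents that add atoms: none
Why: Buffered Dess–Martin oxidation should give the α-alkoxy aldehyde without epimerisation; the aldehyde is used at once.

**Step 11**
Reactants: 18 (2S,5R)-5-[(7Z,9Z)-tetradeca-7,9,13-trien-1-yl]oxolane-2-carbaldehyde; 19 [2-(1,3-dioxolan-2-yl)ethyl]magnesium bromide
Product: 20 (1S)-3-(1,3-dioxolan-2-yl)-1-[(2S,5R)-5-[(7Z,9Z)-tetradeca-7,9,13-trien-1-yl]oxolan-2-yl]propan-1-ol
Conditions: MgBr2·OEt2, CH2Cl2, −78 °C; then 19 (THF solution), −78 °C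
Reagents that add atoms: none
Why: Cram-chelate Grignard addition: MgBr2 bridges the aldehyde oxygen and the ring oxygen and the nucleophile adds to the chelate from the face opposite the ring C3 methylene, which should set the new carbinol as (S), threo to the ring C–O bond.

**Step 12**
Reactants: 20 (1S)-3-(1,3-dioxolan-2-yl)-1-[(2S,5R)-5-[(7Z,9Z)-tetradeca-7,9,13-trien-1-yl]oxolan-2-yl]propan-1-ol
Product: 21 (1S)-3-(1,3-dioxolan-2-yl)-1-[(2S,5R)-5-[(7Z,9Z)-tetradeca-7,9,13-trien-1-yl]oxolan-2-yl]propyl methanesulfonate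
Conditions: MsCl, Et3N, CH2Cl2, 0 °C
Reagents that add atoms: methanesulfonyl chloride, CS(Cl)(=O)=O
Why: Mesylation with retention turns the carbinol into the leaving group needed for the later inversion.

**Step 13**
Reactants: 21 (1S)-3-(1,3-dioxolan-2-yl)-1-[(2S,5R)-5-[(7Z,9Z)-tetradeca-7,9,13-trien-1-yl]oxolan-2-yl]propyl methanesulfonate
Product: 22 (1S)-4-oxo-1-[(2S,5R)-5-[(7Z,9Z)-tetradeca-7,9,13-trien-1-yl]oxolan-2-yl]butyl methanesulfonate
Conditions: 1 M HCl, THF, rt
Reagents that add atoms: water, O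
Why: Acid-catalysed acetal hydrolysis unmasks the aldehyde; the secondary mesylate, the ring ether and the alkenes should survive dilute acid at room temperature.

**Step 14**
Reactants: 22 (1S)-4-oxo-1-[(2S,5R)-5-[(7Z,9Z)-tetradeca-7,9,13-trien-1-yl]oxolan-2-yl]butyl methanesulfonate
Product: 23 methyl (2E,6S)-6-(methanesulfonyloxy)-6-[(2S,5R)-5-[(7Z,9Z)-tetradeca-7,9,13-trien-1-yl]oxolan-2-yl]hex-2-enoate
Conditions: Ph3P=CHCO2Me, CH2Cl2, rt
Reagents that add atoms: methyl 2-(triphenyl-λ5-phosphanylidene)acetate, COC(=O)C=P(c1ccccc1)(c1ccccc1)c1ccccc1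
Why: Wittig olefination with the stabilised ylide should give the (E)-enoate under neutral conditions that leave the mesylate intact.

**Step 15**
Reactants: 23 methyl (2E,6S)-6-(methanesulfonyloxy)-6-[(2S,5R)-5-[(7Z,9Z)-tetradeca-7,9,13-trien-1-yl]oxolan-2-yl]hex-2-enoate
Product: 25 methyl 2-[(3R,6R)-6-[(2S,5R)-5-[(7Z,9Z)-tetradeca-7,9,13-trien-1-yl]oxolan-2-yl]-1,2-dioxan-3-yl]acetate, via hydroperoxy enoate 24 (not isolated)
Conditions: H2O2 (50% aq., excess), CsOH·H2O, DMF, 0 °C → rt; then Et2NH (cat.), CF3CH2OH, rt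
Reagents that add atoms: hydrogen peroxide, OO
Why: Hydroperoxide anion displaces the secondary mesylate by SN2 with inversion (S to R at the future dioxane C6), and the hydroperoxide then closes by reversible 6-exo-trig oxa-Michael addition to the enoate, which under thermodynamic control should place the acetate arm equatorial and trans to the oxolane substituent (3R).

**Step 16**
Reactants: 25 methyl 2-[(3R,6R)-6-[(2S,5R)-5-[(7Z,9Z)-tetradeca-7,9,13-trien-1-yl]oxolan-2-yl]-1,2-dioxan-3-yl]acetate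
Product: 26 2-[(3R,6R)-6-[(2S,5R)-5-[(7Z,9Z)-tetradeca-7,9,13-trien-1-yl]oxolan-2-yl]-1,2-dioxan-3-yl]acetic acid
Conditions: LiOH·H2O, THF–H2O, 0 °C; then 0.5 M HCl to pH 4
Reagents that add atoms: lithium hydroxide, [Li+].[OH-]
Why: Mild saponification of the methyl ester at 0 °C, which should be faster than base-induced opening of the dialkyl peroxide, followed by careful acidification gives the acid.

**Compound list**

1 | hex-1-en-5-yne | C=CCCC#C | starting material
2 | 6-bromohex-1-en-5-yne | C=CCCC#CBr | intermediate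
3 | hept-6-yn-1-ol | C#CCCCCCO | starting material
4 | tridec-12-ene-6,8-diyn-1-ol | C=CCCC#CC#CCCCCCO | intermediate
5 | (6Z,8Z)-trideca-6,8,12-trien-1-ol | C=CCC/C=C\C=C/CCCCCO | intermediate
6 | (5Z,7Z)-13-bromotrideca-1,5,7-triene | C=CCC/C=C\C=C/CCCCCBr | intermediate
7 | (2S)-oxiran-2-ylmethyl 4-methylbenzenesulfonate | Cc1ccc(cc1)S(=O)(=O)OC[C@@H]1CO1 | starting material
8 | [(6Z,8Z)-trideca-6,8,12-trien-1-yl]magnesium bromide | C=CCC/C=C\C=C/CCCCC[Mg]Br | intermediate
9 | (2S,9Z,11Z)-2-hydroxyhexadeca-9,11,15-trien-1-yl 4-methylbenzenesulfonate | C=CCC/C=C\C=C/CCCCCC[C@H](O)COS(=O)(=O)c1ccc(C)cc1 | intermediate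
10 | (2S,9Z,11Z)-hexadeca-9,11,15-triene-1,2-diyl bis(4-methylbenzenesulfonate) | C=CCC/C=C\C=C/CCCCCC[C@H](OS(=O)(=O)c1ccc(C)cc1)COS(=O)(=O)c1ccc(C)cc1 | intermediate
11 | (2R)-3-chloropropane-1,2-diol | ClC[C@@H](CO)O | starting material
12 | (2R)-1-chloro-3-{[tri(propan-2-yl)silyl]oxy}propan-2-ol | ClC[C@@H](CO[Si](C(C)C)(C(C)C)C(C)C)O | intermediate
13 | lithium (2R)-1-chloro-3-{[tri(propan-2-yl)silyl]oxy}propan-2-olate | ClC[C@@H](CO[Si](C(C)C)(C(C)C)C(C)C)O[Li] | intermediate
14 | lithium (2S)-1-lithio-3-{[tri(propan-2-yl)silyl]oxy}propan-2-olate | [Li]C[C@@H](CO[Si](C(C)C)(C(C)C)C(C)C)O[Li] | intermediate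
15 | lithium (2S,5S,12Z,14Z)-5-(tosyloxy)-1-{[tri(propan-2-yl)silyl]oxy}nonadeca-12,14,18-trien-2-olate | C=CCC/C=C\C=C/CCCCCC[C@H](OS(=O)(=O)c1ccc(C)cc1)CC[C@@H](CO[Si](C(C)C)(C(C)C)C(C)C)O[Li] | intermediate
16 | tri(propan-2-yl){[(2S,5R)-5-[(7Z,9Z)-tetradeca-7,9,13-trien-1-yl]oxolan-2-yl]methoxy}silane | C=CCC/C=C\C=C/CCCCCC[C@@H]1CC[C@@H](CO[Si](C(C)C)(C(C)C)C(C)C)O1 | intermediate
17 | [(2S,5R)-5-[(7Z,9Z)-tetradeca-7,9,13-trien-1-yl]oxolan-2-yl]methanol | C=CCC/C=C\C=C/CCCCCC[C@@H]1CC[C@@H](CO)O1 | intermediate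
18 | (2S,5R)-5-[(7Z,9Z)-tetradeca-7,9,13-trien-1-yl]oxolane-2-carbaldehyde | C=CCC/C=C\C=C/CCCCCC[C@@H]1CC[C@@H](C=O)O1 | intermediate
19 | [2-(1,3-dioxolan-2-yl)ethyl]magnesium bromide | Br[Mg]CCC1OCCO1 | starting material
20 | (1S)-3-(1,3-dioxolan-2-yl)-1-[(2S,5R)-5-[(7Z,9Z)-tetradeca-7,9,13-trien-1-yl]oxolan-2-yl]propan-1-ol | C=CCC/C=C\C=C/CCCCCC[C@@H]1CC[C@@H]([C@@H](O)CCC2OCCO2)O1 | intermediate
21 | (1S)-3-(1,3-dioxolan-2-yl)-1-[(2S,5R)-5-[(7Z,9Z)-tetradeca-7,9,13-trien-1-yl]oxolan-2-yl]propyl methanesulfonate | C=CCC/C=C\C=C/CCCCCC[C@@H]1CC[C@@H]([C@@H](OS(C)(=O)=O)CCC2OCCO2)O1 | intermediate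
22 | (1S)-4-oxo-1-[(2S,5R)-5-[(7Z,9Z)-tetradeca-7,9,13-trien-1-yl]oxolan-2-yl]butyl methanesulfonate | C=CCC/C=C\C=C/CCCCCC[C@@H]1CC[C@@H]([C@@H](OS(C)(=O)=O)CCC=O)O1 | intermediate
23 | methyl (2E,6S)-6-(methanesulfonyloxy)-6-[(2S,5R)-5-[(7Z,9Z)-tetradeca-7,9,13-trien-1-yl]oxolan-2-yl]hex-2-enoate | C=CCC/C=C\C=C/CCCCCC[C@@H]1CC[C@@H]([C@@H](OS(C)(=O)=O)CC/C=C/C(=O)OC)O1 | intermediate
24 | methyl (2E,6R)-6-hydroperoxy-6-[(2S,5R)-5-[(7Z,9Z)-tetradeca-7,9,13-trien-1-yl]oxolan-2-yl]hex-2-enoate | C=CCC/C=C\C=C/CCCCCC[C@@H]1CC[C@@H]([C@H](OO)CC/C=C/C(=O)OC)O1 | intermediate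
25 | methyl 2-[(3R,6R)-6-[(2S,5R)-5-[(7Z,9Z)-tetradeca-7,9,13-trien-1-yl]oxolan-2-yl]-1,2-dioxan-3-yl]acetate | C=CCC/C=C\C=C/CCCCCC[C@@H]1CC[C@@H]([C@H]2CC[C@H](CC(=O)OC)OO2)O1 | intermediate
26 | 2-[(3R,6R)-6-[(2S,5R)-5-[(7Z,9Z)-tetradeca-7,9,13-trien-1-yl]oxolan-2-yl]-1,2-dioxan-3-yl]acetic acid | C=CCC/C=C\C=C/CCCCCC[C@@H]1CC[C@@H]([C@H]2CC[C@H](CC(=O)O)OO2)O1 | target

**Step count and risks**

Total step count: 16. Longest linear sequence: 15 steps (steps 1–6, then 8–16; step 7 is a one-step side branch).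

Steps most likely to fail:

1. Step 8 (proposed new method). The β-lithioalkoxide may lose lithium oxide by β-elimination before the slow displacement at a primary carbon that carries a β-sulfonyloxy group. The organolithium may also attack at sulfur, or the secondary tosylate may undergo 1,2-elimination. Fallback with known chemistry, setting out from 6 and coming back at 17: the Grignard reagent of 6 opens (2S)-2-(but-3-en-1-yl)oxirane (C=CCC[C@H]1CO1) at its unsubstituted carbon under CuI catalysis to give (5R,12Z,14Z)-nonadeca-1,12,14,18-tetraen-5-ol F1, which carries the ring C5 stereocentre with retention. Aerobic oxidative cyclisation of this 4-pentenol-type alcohol (Mukaiyama type; Co(modp)2, modp = 1-morpholinocarbamoyl-4,4-dimethylpentane-1,3-dionate, divalent cobalt; O2, t-BuOOH, i-PrOH, 55 °C) closes the 2,5-trans oxolane with its hydroxymethyl group and gives 17. The route then continues at step 10.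

2. Step 15. Intermolecular SN2 at a secondary carbon next to the ring oxygen may be slow, so that E2 elimination, attack of hydroperoxide anion on the enoate or ester, or incomplete equilibration at dioxane C3 takes over. Fallback, setting out from 20 and coming back at 25: triflation (Tf2O, 2,6-lutidine, CH2Cl2, −78 °C) gives (1S)-3-(1,3-dioxolan-2-yl)-1-[(2S,5R)-5-[(7Z,9Z)-tetradeca-7,9,13-trien-1-yl]oxolan-2-yl]propyl trifluoromethanesulfonate F2. Anhydrous H2O2 in Et2O at −40 → 0 °C displaces the far better leaving group with inversion, with no enoate present, to give 2-[(3R)-3-hydroperoxy-3-[(2S,5R)-5-[(7Z,9Z)-tetradeca-7,9,13-trien-1-yl]oxolan-2-yl]propyl]-1,3-dioxolane F3. TsOH in MeOH closes the hydroperoxy acetal to (2S,5R)-2-[(3R)-6-methoxy-1,2-dioxan-3-yl]-5-[(7Z,9Z)-tetradeca-7,9,13-trien-1-yl]oxolane F4 (both acetal epimers). TMSOTf-promoted addition of 1-(tert-butyldimethylsilyloxy)-1-methoxyethene (C=C(OC)O[Si](C)(C)C(C)(C)C) to the derived peroxycarbenium ion in CH2Cl2 at −78 °C forms the acetate arm by C–C bond formation and gives 25 after separation of the C3 epimer.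

3. Step 11. Chelate control may be insufficient when THF from the reagent solution competes for magnesium, so that Felkin–Anh addition erodes the facial selectivity. Fallback, setting out from 18 and coming back at 20: addition of 19 without selectivity gives 20 together with (1R)-3-(1,3-dioxolan-2-yl)-1-[(2S,5R)-5-[(7Z,9Z)-tetradeca-7,9,13-trien-1-yl]oxolan-2-yl]propan-1-ol F5. Dess–Martin oxidation of the mixture gives 3-(1,3-dioxolan-2-yl)-1-[(2S,5R)-5-[(7Z,9Z)-tetradeca-7,9,13-trien-1-yl]oxolan-2-yl]propan-1-one F6. Reduction with LiBH(s-Bu)3 in THF at −78 °C under Felkin–Anh control (hydride anti to the ring C–O bond) should return the threo alcohol 20.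

**Further compounds**

F1 | step 8 | (5R,12Z,14Z)-nonadeca-1,12,14,18-tetraen-5-ol | C=CCC/C=C\C=C/CCCCCC[C@@H](O)CCC=C
F2 | step 15 | (1S)-3-(1,3-dioxolan-2-yl)-1-[(2S,5R)-5-[(7Z,9Z)-tetradeca-7,9,13-trien-1-yl]oxolan-2-yl]propyl trifluoromethanesulfonate | C=CCC/C=C\C=C/CCCCCC[C@@H]1CC[C@@H]([C@@H](OS(=O)(=O)C(F)(F)F)CCC2OCCO2)O1
F3 | step 15 | 2-[(3R)-3-hydroperoxy-3-[(2S,5R)-5-[(7Z,9Z)-tetradeca-7,9,13-trien-1-yl]oxolan-2-yl]propyl]-1,3-dioxolane | C=CCC/C=C\C=C/CCCCCC[C@@H]1CC[C@@H]([C@H](OO)CCC2OCCO2)O1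
F4 | step 15 | (2S,5R)-2-[(3R)-6-methoxy-1,2-dioxan-3-yl]-5-[(7Z,9Z)-tetradeca-7,9,13-trien-1-yl]oxolane (both epimers at the acetal carbon) | C=CCC/C=C\C=C/CCCCCC[C@@H]1CC[C@@H]([C@H]2CCC(OC)OO2)O1
F5 | step 11 | (1R)-3-(1,3-dioxolan-2-yl)-1-[(2S,5R)-5-[(7Z,9Z)-tetradeca-7,9,13-trien-1-yl]oxolan-2-yl]propan-1-ol | C=CCC/C=C\C=C/CCCCCC[C@@H]1CC[C@@H]([C@H](O)CCC2OCCO2)O1
F6 | step 11 | 3-(1,3-dioxolan-2-yl)-1-[(2S,5R)-5-[(7Z,9Z)-tetradeca-7,9,13-trien-1-yl]oxolan-2-yl]propan-1-one | C=CCC/C=C\C=C/CCCCCC[C@@H]1CC[C@@H](C(=O)CCC2OCCO2)O1
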